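The runs were computed for an exercise, and the scatter is random.

The ratio I watch is the rate at which target is made over the rate at which it is used up. At a ratio of one the two are equal and target stands still, so that steady state is my zero.

the same everywhere: reagent in the second phase 0.525 M
- alpha: starting material 1.1 M; run made earlier
- flask: starting material 0.75 M; time 5.0 h; volume of the second phase over the first 2.0

alpha run (percent of the starting material charged)

| time / min | target / % | starting material / % |
|---|---|---|
| 5.00 | 0.4 | 100.3 |
| 8.00 | 0.2 | 99.5 |
| 12.0 | 0 | 99.7 |
| 15.0 | 0.6 | 99.1 |
| 25.0 | 1.1 | 98.8 |
| 40.0 | 1.7 | 97.4 |
| 60.0 | 3.4 | 95.0 |

(readings scatter by 0.3 percentage points)

- in the second phase: reagent in the second phase; everything else is in the first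
- charges count per volume of the first phase; a concentration in a rate is the amount of a species over the volume of its own phase; every rate counts per litre of the first phase
- the numbers in the tables scatter by 0.3 percentage points (one standard deviation)
- on the list of suspects stand: target -> over-reaction product; reagent in the reaction phase <-> reagent in the second phase; starting material + reagent in the reaction phase <-> target
- the earlier runs hold the two phases in the same ratio of volumes as the flask asked about

- grey: doubling the transfer coefficient of the reagent in the second phase, all else as stated
- violet: doubling the amount of reagent in the second phase, all else as stated

* amount of target at 5.0 h, in percent of the starting material charged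
* the change that raises the amount of target at 5.0 h, in percent of the starting material charged most ("none" if none brings more than 2 percentage points) (grey / violet / none)
* amount of target at 5.0 h, in percent of the starting material charged, after violet

By 60.0 min the alpha run is missing 1.6 percentage points from starting material plus target, which I take as over-reaction product, though each reading scatters by 0.3 points. Dividing this by the area under the target readings gives k = 0.0187 /min, the over-reaction constant, read with that scatter. Its half-life is 0.619 h. Since that is shorter than 5.0 h, I expect target in the flask to sit near the level r/k, where r is the loss of starting material per minute as a share of its charge. The last span of alpha gives r = 0.00120 /min, so the level is 6.43%.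

| Setting turned | What I expect of r | Target by hand |
|---|---|---|
| Starting material, 1.1 M to 0.75 M | unchanged, as it counts per charge | 6.43% |
| Time, to 5.0 h | unchanged while r holds | 6.43% |
| Grey | reached earlier, late value unchanged | 6.43% |
| Violet | doubled, if it follows the reagent charge | 12.9% |

I commit to 6.43% for the flask and to violet as the best change, with 12.9% as my estimate after it. The forecast is lower: 5% (3% to 9%), with violet best at 8% (5% to 14%). Its ground is that “the target is already over-reacting”.

The flask gives 4.59% of target at 5.0 h; violet gains 3.2 points, reaching 7.76%, and grey gains 0.27 points.

    target → over-reaction product (k = 0.0190 /min)
    reagent in the reaction phase ⇌ reagent in the second phase, rate k2*([reagent in the reaction phase] - [reagent in the second phase]/K2) per volume of the first phase (partition coefficient = 1.10, kL = 0.00760 /min)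
    starting material + reagent in the reaction phase ⇌ target (K = 3.50 /M, k = 0.0420 /M/min)

At 5.0 h target in the flask is made at 0.885 of the rate at which it is used up, each step taken net. Between 2.50 h and 5.00 h starting material in the flask falls from 83.5% to 69.6%, and this loss over k gives 4.96%. The same flask read at 12 h has starting material down to 48.6%, and the same reckoning from 5.00 h gives 2.67%, between the 4.59% target at the start of that span and the 1.82% at its end.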